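Treat the fall of the complex with one exchanged, which the starting complex forms with incoming ligand, in the west run as one first-order approach to a plateau, a rate that integrates in closed form: the excess over the plateau halves in equal intervals.

in all of them: starting complex 0.020 M
- west: incoming ligand 1.5 equiv; temperature 25 °C; the very flask that is asked about, followed so far
- north-east: incoming ligand 1.5 equiv; temperature 10 °C; run made earlier
- flask: incoming ligand 1.50 equiv; temperature 25 °C; time 12 min

- west (time / min: complex with one exchanged / %): 0.500: 51; 1.33: 44; 3.00: 36; 8.00: 25
- north-east (time / min: complex with one exchanged / %): 1.00: 63; 3.00: 56; 6.00: 45; 15.0: 38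

(standard deviation of a reading: 2 percentage points)

- amber: at 12 min take out 90 % of the complex with one exchanged then present, then wait 12 min
- violet: at 12 min raise the temperature by 20 K, then wait 12 min
- red: at 12 min add incoming ligand, 50.0 % of the amount charged, then wait 12 min
- blue: change nothing and wait 12 min more

- what is taken out of complex with one exchanged is counted as made
- additions bring no volume worth counting

* complex with one exchanged, in percent of the starting complex first charged, at 12 min
* the remedy with the largest gain of complex with one exchanged, or "none" below 2 percentage points (amber / violet / red / blue / none)
* complex with one exchanged present, with what was taken out counted in, in percent of the starting complex first charged, after violet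
* complex with one exchanged present, with what was taken out counted in, in percent of the starting complex first charged, after blue

My reckoning sets two times against each other, the half-life of that excess and the wait. The west gap from 3.00 min to 8.00 min is twice the gap from 0.500 min to 3.00 min, so the excess shrinks by one factor over the earlier gap and by its square over the later one, and the drops of 15 percentage points and 11 points make that factor 0.492. As readings with their scatter, this gives a plateau of 21.5 % and a fall half-life of 2.44 min, the time in which the excess over the plateau halves.

Counting on from 25 %, I commit to 22.6 % at 12 min, and blue, 4.92 half-lives later, gives 21.5 %. The north-east reading of 38 % at 15.0 min resembles the west 36 % at 3.00 min, as readings a clock stretched 5.00-fold, so, on the assumption that the plateau does not move with temperature, I expect violet to reach that same 21.5 %. If the plateau is a fixed share of the complex remaining, amber gains 15 points, more than blue's −1.1 points; no run varies the ligand, so I put red beside blue and choose amber.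

The forecast also names amber but stands lower than my reckoning, with 21 % (18 % to 24 %), 14 % after violet and 18 % after blue: "Violet therefore only runs further down the same curve".

The flask gives 25.7 %, 19.8 % after violet, 23.8 % after blue, and amber with a gain of 15 points.

    starting complex + incoming ligand ⇌ leaving ligand + complex with one exchanged (K = 5.60, k = 7.00 L mol⁻¹ s⁻¹, Ea = 48.0 kJ mol⁻¹, ΔH = −38.0 kJ mol⁻¹)
    complex with one exchanged ⇌ isomer of the product (K = 1.40, k = 0.00210 s⁻¹, Ea = 84.0 kJ mol⁻¹, ΔH = −37.0 kJ mol⁻¹)
    complex with two exchanged + incoming ligand ⇌ leaving ligand + complex with three exchanged (K = 51.0, k = 6.20 L mol⁻¹ s⁻¹, Ea = 56.0 kJ mol⁻¹, ΔH = −32.0 kJ mol⁻¹)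
    complex with one exchanged + incoming ligand ⇌ leaving ligand + complex with two exchanged (K = 0.280, k = 3.90 L mol⁻¹ s⁻¹, Ea = 58.0 kJ mol⁻¹, ΔH = −18.0 kJ mol⁻¹)
    2 incoming ligand → self-condensation product (k = 0.450 L mol⁻¹ s⁻¹, Ea = 60.0 kJ mol⁻¹)
    (constants at 25 °C)

In this flask at 12.0 min the first exchange, taken alone and both ways together, relaxes with a half-life of 0.124 min, far shorter than the fall half-life read from the west run, while the isomer of the product climbs from 7.02 % at 1.20 min to 27.8 % at 12.0 min. Carried from 25.7 % with my plateau, the fall half-life gives 21.6 % after blue, where the flask holds 23.8 %. In the neighbouring flask run at 0 °C, my stretch, as an estimate, lengthens it to 35.7 min, longer than the 12 min that flask runs, and at that time it stands at 56.9 %.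

Readings and results were generated by integration for substances that don't exist, and the scatter is random.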